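## Retrosynthetic overview
1. The target comes from its 2',4'-bis-TBS ether by buffered fluoride in the last step. Ring B is bought.
2. Rings C and A are both closed in one flask from an acyclic chain, tert-butyl (9S)-9-aryl-9-silyloxy-4-lavandulyl-3,5,7-trioxononanoate. Ring C forms first (carbinol O onto the C5 ketone, loss of H2O). Ring A follows (loss of t-BuOH gives an acylketene, C6–C1 closure, aromatisation).
3. The O1–C8a bond is fixed next to the lavandulyl-bearing carbon before ring A exists, so only the 8-lavandulyl isomer can form. C2 keeps the configuration set in the aldol step.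
4. The chain comes from the trianion of a 4-lavandulyl-3,5-dioxohexanoate and an (S)-beta-silyloxy thioester, made by catalytic asymmetric acetate aldol on the protected aldehyde.
5. The diketo ester comes from tert-butyl acetoacetate dianion, (S)-lavandulyl iodide and the Weinreb acetamide. The iodide comes from an Evans deconjugative prenylation of the senecioyl imide.

Assumption: 2,4-dihydroxy-5-methoxybenzaldehyde is taken as a purchasable catalogue building block.

## Route

Step 1
Reactants: 1 (S)-4-benzyloxazolidin-2-one; 2 3-methylbut-2-enoyl chloride (senecioyl chloride)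
Product: 3 (S)-4-benzyl-3-(3-methylbut-2-enoyl)oxazolidin-2-one
Conditions: n-BuLi (1.0 equiv), THF, −78 °C; then 2, −78 → 0 °C
Reagents that add atoms: none
Why: N-acylation of the lithiated Evans oxazolidinone by an acid chloride is standard imide formation and creates no stereocentre.

Step 2
Reactants: 3 (S)-4-benzyl-3-(3-methylbut-2-enoyl)oxazolidin-2-one; 4 1-bromo-3-methylbut-2-ene (prenyl bromide)
Product: 5 (S)-4-benzyl-3-[(2S)-5-methyl-2-(prop-1-en-2-yl)hex-4-enoyl]oxazolidin-2-one
Conditions: NaN(SiMe3)2 (1.1 equiv), THF, −78 °C, 45 min; then 4 (1.5 equiv), −78 → −30 °C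
Reagents that add atoms: none
Why: Deconjugative Evans alkylation, in which gamma-deprotonation gives the chelated Z-dienolate that reacts at its alpha-carbon on the face opposite the benzyl group, so the (S)-auxiliary sets the new centre as (S) (same facial sense as the propionyl imide/allyl iodide benchmark) and leaves the isopropenyl group.

Step 3
Reactants: 5 (S)-4-benzyl-3-[(2S)-5-methyl-2-(prop-1-en-2-yl)hex-4-enoyl]oxazolidin-2-one
Product: 6 (S)-lavandulol [(2S)-5-methyl-2-(prop-1-en-2-yl)hex-4-en-1-ol]
Conditions: LiBH4 (1.2 equiv), H2O (1.2 equiv), Et2O, 0 °C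
Reagents that add atoms: none
Why: Reductive cleavage of the imide by borohydride takes the exocyclic acyl group straight to the primary alcohol without enolising the beta,gamma-unsaturated centre, and the auxiliary is recovered.

Step 4
Reactants: 6 (S)-lavandulol
Product: 7 (S)-lavandulyl iodide [(2S)-1-iodo-5-methyl-2-(prop-1-en-2-yl)hex-4-ene]
Conditions: I2, PPh3, imidazole, CH2Cl2, 0 → 23 °C, dark
Reagents that add atoms: iodine, [I][I]
Why: Appel-type (Garegg–Samuelsson) iodination is an SN2 displacement at the primary carbon under neutral conditions, so the adjacent stereocentre and both alkenes are untouched.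

Step 5
Reactants: 8 tert-butyl acetoacetate; 7 (S)-lavandulyl iodide; 9 N-methoxy-N-methylacetamide
Product: 11 tert-butyl 4-[(2R)-5-methyl-2-(prop-1-en-2-yl)hex-4-en-1-yl]-3,5-dioxohexanoate, via gamma-alkylated keto ester 10 (not isolated)
Conditions: 8 (1.3 equiv), NaH, THF, 0 °C; n-BuLi, 0 °C; 7, 0 → 23 °C; then LiN(iPr)2 (1.4 equiv), −78 → 0 °C; 9, −78 → 0 °C; AcOH quench
Reagents that add atoms: none
Why: Weiler dianion chemistry, in which the last-formed gamma-carbanion displaces the primary iodide and the regenerated dianion is then acylated at the same carbon by the Weinreb amide (its chelated adduct stops over-reaction), while the new C4 centre is enolisable and ends as an sp2 ring carbon, so its configuration does not matter.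

Step 6
Reactants: 12 2,4-dihydroxy-5-methoxybenzaldehyde
Product: 13 2,4-bis(tert-butyldimethylsilyloxy)-5-methoxybenzaldehyde
Conditions: TBSCl (2.4 equiv), imidazole (5 equiv), DMF, 23 °C
Reagents that add atoms: tert-butyldimethylsilyl chloride, CC(C)(C)[Si](C)(C)Cl
Why: Standard Corey silylation of both phenols gives groups that survive amide bases, mild acid and 110 °C and that leave at the end with fluoride, which does not touch the alkenes.

Step 7
Reactants: 14 S-tert-butyl thioacetate
Product: 15 1-(tert-butylthio)-1-(trimethylsilyloxy)ethene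
Conditions: LiN(iPr)2, THF, −78 °C; Me3SiCl, −78 → 0 °C; distil
Reagents that add atoms: chlorotrimethylsilane, C[Si](C)(C)Cl
Why: O-silylation of the lithium thioester enolate gives the silyl ketene thioacetal needed for the Mukaiyama aldol.

Step 8
Reactants: 13 2,4-bis(tert-butyldimethylsilyloxy)-5-methoxybenzaldehyde; 15 1-(tert-butylthio)-1-(trimethylsilyloxy)ethene
Product: 16 S-tert-butyl (3S)-3-[2,4-bis(tert-butyldimethylsilyloxy)-5-methoxyphenyl]-3-(trimethylsilyloxy)propanethioate
Conditions: (S)-BINOL (20 mol %), Ti(OiPr)4 (20 mol %), 4 Å MS, Et2O, −20 °C; pH 7 work-up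
Reagents that add atoms: none
Why: Keck catalytic asymmetric Mukaiyama acetate aldol, in which the (S)-BINOL–Ti(OiPr)4 complex exposes the Si face of the aromatic aldehyde (the sense this catalyst family shows with benzaldehyde), so the carbinol centre is (S), and silyl transfer delivers the Me3Si ether directly.

Step 9
Reactants: 11 tert-butyl 4-[(2R)-lavandulyl]-3,5-dioxohexanoate; 16 S-tert-butyl (3S)-3-aryl-3-(trimethylsilyloxy)propanethioate
Product: 17 tert-butyl (9S)-9-[2,4-bis(tert-butyldimethylsilyloxy)-5-methoxyphenyl]-4-[(2R)-5-methyl-2-(prop-1-en-2-yl)hex-4-en-1-yl]-3,5,7-trioxo-9-(trimethylsilyloxy)nonanoate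
Conditions: 11 (2.0 equiv), LiN(iPr)2 (6.2 equiv), THF, −78 → 0 °C; then 16, −78 °C, 1 h; AcOH, −78 °C; short silica plug, excess 11 recovered
Reagents that add atoms: none
Why: Harris-type polyanion Claisen acylation, in which only the terminal, last-formed CH2 carbanion of the trianion is reactive and adds to the electrophilic thioester at −78 °C faster than it enolises it, while the silyl-protected (S)-centre is not involved.

Step 10
Reactants: 17 tert-butyl (9S)-9-aryl-4-[(2R)-lavandulyl]-3,5,7-trioxo-9-(trimethylsilyloxy)nonanoate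
Product: 21 (2S)-2-[2,4-bis(tert-butyldimethylsilyloxy)-5-methoxyphenyl]-5,7-dihydroxy-8-[(2R)-5-methyl-2-(prop-1-en-2-yl)hex-4-en-1-yl]chroman-4-one, via free carbinol 18 (not isolated), via dihydropyranone 19 (not isolated), via acylketene 20 (not isolated)
Conditions: (PhO)2P(O)OH (5 mol %), H2O (0.5 equiv), PhMe, 23 °C, 2 h; then 2,6-lutidine (20 mol %), 4 Å MS, dilute to 5 mM, 110 °C, 4 h, t-BuOH distilled off
Reagents that add atoms: none
Why: Proposed new method: mild acid frees the C9 carbinol, whose oxygen can reach only the C5 ketone through a six-membered hemiketal and dehydrates to the 2,3-dihydropyran-4-one (ring C, the classical cyclodehydration of a delta-hydroxy-beta-diketone, in which the C–O bond at the stereocentre is never broken, so (S) is retained and O1 is locked next to the lavandulyl carbon); neutral thermolysis of the tert-butyl beta-keto ester then gives acylketene 20 (Witzeman-type ketene generation), where the usual 2-pyrone O-trapping is impossible because that oxygen is now the ring ether, so the enolised dienylketene closes by 6-pi electrocyclisation/C-acylation at the nucleophilic enol-ether carbon and tautomerises to the phloroglucinol (ring A); the closest known reactions are the last step of the Danheiser benzannulation, the Harris Claisen-type cyclisation of 3,5,7-triketo esters to acylphloroglucinols and Barrett's ketene-based resorcylate aromatisations.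

Step 11
Reactants: 21 (2S)-2-[2,4-bis(tert-butyldimethylsilyloxy)-5-methoxyphenyl]-5,7-dihydroxy-8-[(2R)-lavandulyl]chroman-4-one
Product: 22 (2S)-2-(2,4-dihydroxy-5-methoxyphenyl)-5,7-dihydroxy-8-[(2R)-5-methyl-2-(prop-1-en-2-yl)hex-4-en-1-yl]chroman-4-one (CNP0323048.1)
Conditions: Bu4NF (2.4 equiv), AcOH (3 equiv), THF, 0 °C, 30 min
Reagents that add atoms: none
Why: Fluoride cleavage of aryl silyl ethers, with AcOH buffering so that phenoxides, and with them retro-oxa-Michael opening to the chalcone (racemisation at C2), do not build up, and with both alkenes inert.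

## Compound list
1 | (S)-4-benzyloxazolidin-2-one | O=C1N[C@@H](Cc2ccccc2)CO1 | starting material
2 | 3-methylbut-2-enoyl chloride | CC(C)=CC(=O)Cl | starting material
3 | (S)-4-benzyl-3-(3-methylbut-2-enoyl)oxazolidin-2-one | CC(C)=CC(=O)N1[C@@H](Cc2ccccc2)COC1=O | intermediate
4 | 1-bromo-3-methylbut-2-ene | CC(C)=CCBr | starting material
5 | (S)-4-benzyl-3-[(2S)-5-methyl-2-(prop-1-en-2-yl)hex-4-enoyl]oxazolidin-2-one | C=C(C)[C@H](CC=C(C)C)C(=O)N1[C@@H](Cc2ccccc2)COC1=O | intermediate
6 | (S)-lavandulol | C=C(C)[C@H](CC=C(C)C)CO | intermediate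
7 | (S)-lavandulyl iodide | C=C(C)[C@H](CC=C(C)C)CI | intermediate
8 | tert-butyl acetoacetate | CC(=O)CC(=O)OC(C)(C)C | starting material
9 | N-methoxy-N-methylacetamide | CC(=O)N(C)OC | starting material
10 | tert-butyl (6S)-9-methyl-3-oxo-6-(prop-1-en-2-yl)dec-8-enoate | C=C(C)[C@H](CC=C(C)C)CCC(=O)CC(=O)OC(C)(C)C | intermediate (not isolated)
11 | tert-butyl 4-[(2R)-5-methyl-2-(prop-1-en-2-yl)hex-4-en-1-yl]-3,5-dioxohexanoate (C4 epimers, enol tautomers) | C=C(C)[C@H](CC=C(C)C)CC(C(C)=O)C(=O)CC(=O)OC(C)(C)C | intermediate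
12 | 2,4-dihydroxy-5-methoxybenzaldehyde | O=Cc1cc(OC)c(O)cc1O | starting material
13 | 2,4-bis(tert-butyldimethylsilyloxy)-5-methoxybenzaldehyde | O=Cc1cc(OC)c(O[Si](C)(C)C(C)(C)C)cc1O[Si](C)(C)C(C)(C)C | intermediate
14 | S-tert-butyl thioacetate | CC(=O)SC(C)(C)C | starting material
15 | 1-(tert-butylthio)-1-(trimethylsilyloxy)ethene | C=C(O[Si](C)(C)C)SC(C)(C)C | intermediate
16 | S-tert-butyl (3S)-3-[2,4-bis(TBSO)-5-methoxyphenyl]-3-(trimethylsilyloxy)propanethioate | C[Si](C)(C)O[C@H](c1cc(OC)c(O[Si](C)(C)C(C)(C)C)cc1O[Si](C)(C)C(C)(C)C)CC(=O)SC(C)(C)C | intermediate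
17 | tert-butyl (9S)-9-[2,4-bis(TBSO)-5-methoxyphenyl]-4-[(2R)-lavandulyl]-3,5,7-trioxo-9-(trimethylsilyloxy)nonanoate (C4 epimers, tautomers) | C=C(C)[C@H](CC=C(C)C)CC(C(=O)CC(=O)OC(C)(C)C)C(=O)CC(=O)C[C@H](O[Si](C)(C)C)c1cc(OC)c(O[Si](C)(C)C(C)(C)C)cc1O[Si](C)(C)C(C)(C)C | intermediate
18 | tert-butyl (9S)-9-[2,4-bis(TBSO)-5-methoxyphenyl]-9-hydroxy-4-[(2R)-lavandulyl]-3,5,7-trioxononanoate | C=C(C)[C@H](CC=C(C)C)CC(C(=O)CC(=O)OC(C)(C)C)C(=O)CC(=O)C[C@H](O)c1cc(OC)c(O[Si](C)(C)C(C)(C)C)cc1O[Si](C)(C)C(C)(C)C | intermediate (not isolated)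
19 | tert-butyl (6R)-4-{(2S)-2-[2,4-bis(TBSO)-5-methoxyphenyl]-4-oxo-3,4-dihydro-2H-pyran-6-yl}-9-methyl-3-oxo-6-(prop-1-en-2-yl)dec-8-enoate | C=C(C)[C@H](CC=C(C)C)CC(C(=O)CC(=O)OC(C)(C)C)C1=CC(=O)C[C@@H](c2cc(OC)c(O[Si](C)(C)C(C)(C)C)cc2O[Si](C)(C)C(C)(C)C)O1 | intermediate (not isolated)
20 | acylketene formed from 19 by loss of tert-butanol | C=C(C)[C@H](CC=C(C)C)CC(C(=O)C=C=O)C1=CC(=O)C[C@@H](c2cc(OC)c(O[Si](C)(C)C(C)(C)C)cc2O[Si](C)(C)C(C)(C)C)O1 | intermediate (not isolated)
21 | (2S)-2-[2,4-bis(TBSO)-5-methoxyphenyl]-5,7-dihydroxy-8-[(2R)-lavandulyl]chroman-4-one | C=C(C)[C@H](CC=C(C)C)Cc1c(O)cc(O)c2c1O[C@H](c1cc(OC)c(O[Si](C)(C)C(C)(C)C)cc1O[Si](C)(C)C(C)(C)C)CC2=O | intermediate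
22 | (2S)-2-(2,4-dihydroxy-5-methoxyphenyl)-5,7-dihydroxy-8-[(2R)-lavandulyl]chroman-4-one | C=C(C)[C@H](CC=C(C)C)Cc1c(O)cc(O)c2c1O[C@H](c1cc(OC)c(O)cc1O)CC2=O | target

## Step count
- Total steps: 11.
- Longest linear sequence: 8 (steps 1, 2, 3, 4, 5, 9, 10, 11).

## Three steps most likely to fail

**Step 10 (double ring closure).**
- The risks are decarboxylation or oligomerisation of ketene 20 before the weakly nucleophilic enol-ether carbon captures it, and loss of ee at the electron-rich benzylic C–O bond.
- The fallback sets out from 17. The operation is stopped after the acid stage and dihydropyranone 19 is isolated.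
- The tert-butyl ester of 19 is cleaved with Me3SiOTf/2,6-lutidine (CH2Cl2, 0 °C, then pH 5 buffer) to the beta-keto acid F1.
- Ring A is then closed ionically at −40 °C by activating the acid as its mixed anhydride with (CF3CO)2O/2,6-lutidine. This is an intramolecular Friedel–Crafts-type C-acylation of the vinylogous ester instead of a thermal ketene process.
- The fallback comes back to the route at 21.

**Step 9 (trianion acylation).**
- The risks are proton transfer to the trianion and E1cB loss of the silyloxy group from the enolisable thioester. Half of the nucleophile is also consumed as base.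
- The fallback sets out from 16, which is reduced with iBu2AlH (CH2Cl2, −78 °C) to (3S)-3-[2,4-bis(TBSO)-5-methoxyphenyl]-3-(trimethylsilyloxy)propanal F2.
- The trianion of 11 (1.1 equiv) adds to this aldehyde at −78 °C. Aldol addition outruns enolisation and needs no second equivalent of base. The product is the C7 carbinol F3, a mixture of epimers.
- Dess–Martin periodinane with NaHCO3 oxidises the carbinol to the beta-diketone, which comes back to the route at 17.

**Step 5 (dianion alkylation).**
- The risk is that the hard dianion attacks the beta-branched iodide, whose beta-hydrogen is allylic, by E2 instead of SN2.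
- The fallback sets out from 8, 9 and 7 and reverses the order of bond formation.
- The dianion of 8 is first acylated with 9 to tert-butyl 3,5-dioxohexanoate F4.
- The soft, weakly basic monoanion of this diketo ester (Cs2CO3, DMF, 40 °C) is then C-alkylated at C4, its most acidic position, with 7.
- The fallback comes back to the route at 11.

## Further compounds
F1 | step 10 | (6R)-4-{(2S)-2-[2,4-bis(TBSO)-5-methoxyphenyl]-4-oxo-3,4-dihydro-2H-pyran-6-yl}-9-methyl-3-oxo-6-(prop-1-en-2-yl)dec-8-enoic acid | C=C(C)[C@H](CC=C(C)C)CC(C(=O)CC(=O)O)C1=CC(=O)C[C@@H](c2cc(OC)c(O[Si](C)(C)C(C)(C)C)cc2O[Si](C)(C)C(C)(C)C)O1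
F2 | step 9 | (3S)-3-[2,4-bis(TBSO)-5-methoxyphenyl]-3-(trimethylsilyloxy)propanal | C[Si](C)(C)O[C@H](c1cc(OC)c(O[Si](C)(C)C(C)(C)C)cc1O[Si](C)(C)C(C)(C)C)CC=O
F3 | step 9 | tert-butyl (9S)-9-[2,4-bis(TBSO)-5-methoxyphenyl]-7-hydroxy-4-[(2R)-lavandulyl]-3,5-dioxo-9-(trimethylsilyloxy)nonanoate | C=C(C)[C@H](CC=C(C)C)CC(C(=O)CC(=O)OC(C)(C)C)C(=O)CC(O)C[C@H](O[Si](C)(C)C)c1cc(OC)c(O[Si](C)(C)C(C)(C)C)cc1O[Si](C)(C)C(C)(C)C
F4 | step 5 | tert-butyl 3,5-dioxohexanoate | CC(=O)CC(=O)CC(=O)OC(C)(C)C
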